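Ring D, the only ring with two neighbouring aryloxy carbons (C1, C2) beside a C3/C5 resorcinol pair, is not joined to its neighbours by aryl C–O coupling but built between them. An α-aryloxy β-keto ester carrying the E-F-G triaryl ether (C2–C3–C4) and a 3-aryloxypropiolate carrying A-B-C (C1–C6–C5) are united by a Michael addition (C1–C2), Dieckmann closure (C4–C5) and loss of the ester as dimethyl carbonate. One operation thus closes the pentaoxygenated ring, places both hindered ether bonds, which were made beforehand as alkyl and alkynyl ethers, and joins the two halves. Methyl ethers protect all other phenols.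

Key step: step 14

Remarks:
- The rings are lettered A to G along the SMILES string, from the 2,4,6-trihydroxyphenyl end (ring A) to the 3,4,5-trihydroxyphenyl end (ring G).
- In ring D, C1 carries the oxygen to ring C, C2 the oxygen to ring E, C3 to C5 the hydroxyls and C6 the hydrogen.
- ABC-O denotes the 4-[2,6-dimethoxy-4-(2,4,6-trimethoxyphenoxy)phenoxy]-2,6-dimethoxyphenoxy group.
- EFG-O denotes the 4-[3,5-dimethoxy-4-(3,4,5-trimethoxyphenoxy)phenoxy]-3,5-dimethoxyphenoxy group.
- The target has no stereocentre. The only stereo elements on the way are the alkene geometries of 8 and 20 and the transient racemic centres of 18 to 21.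
- Assumption: 1, 3, 11, 13 and 17 are taken as commercial.

Step 1
Reactants: 1 4-bromo-2,6-dimethoxyphenol
Product: 2 2-(benzyloxy)-5-bromo-1,3-dimethoxybenzene
Conditions: BnBr, K2CO3, DMF, rt
Reagents that add atoms: benzyl bromide, BrCc1ccccc1
Why: Williamson etherification of the phenoxide with a benzylic bromide masks the flanked phenol, so that only the bromide end reacts in the later couplings.

Step 2
Reactants: 3 2,4,6-trimethoxyphenol; 2 2-(benzyloxy)-5-bromo-1,3-dimethoxybenzene
Product: 4 2-(benzyloxy)-1,3-dimethoxy-5-(2,4,6-trimethoxyphenoxy)benzene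
Conditions: CuI (10 mol %), picolinic acid (20 mol %), K3PO4, DMSO, 90 °C
Reagents that add atoms: none
Why: Ullmann-type diaryl ether synthesis with copper and picolinic acid is suited to a 2,6-disubstituted phenol and an aryl bromide without ortho substituents.

Step 3
Reactants: 4 2-(benzyloxy)-1,3-dimethoxy-5-(2,4,6-trimethoxyphenoxy)benzene
Product: 5 2,6-dimethoxy-4-(2,4,6-trimethoxyphenoxy)phenol
Conditions: H2 (1 atm), 10% Pd/C, EtOAc–MeOH, rt
Reagents that add atoms: none
Why: Hydrogenolysis of the benzyl ether should free the flanked phenol without touching methyl or diaryl ethers.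

Step 4
Reactants: 5 2,6-dimethoxy-4-(2,4,6-trimethoxyphenoxy)phenol; 2 2-(benzyloxy)-5-bromo-1,3-dimethoxybenzene
Product: 6 2-(benzyloxy)-5-[2,6-dimethoxy-4-(2,4,6-trimethoxyphenoxy)phenoxy]-1,3-dimethoxybenzene
Conditions: CuI (10 mol %), picolinic acid (20 mol %), K3PO4, DMSO, 100 °C
Reagents that add atoms: none
Why: A second Ullmann-type etherification in the same favourable polarity (hindered phenoxide, unhindered aryl bromide) should add ring C.

Step 5
Reactants: 6 2-(benzyloxy)-5-[2,6-dimethoxy-4-(2,4,6-trimethoxyphenoxy)phenoxy]-1,3-dimethoxybenzene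
Product: 7 4-[2,6-dimethoxy-4-(2,4,6-trimethoxyphenoxy)phenoxy]-2,6-dimethoxyphenol (ABC-OH)
Conditions: H2 (1 atm), 10% Pd/C, EtOAc–MeOH, rt
Reagents that add atoms: none
Why: Hydrogenolysis of the benzyl ether should give the triaryl phenol.

Step 6
Reactants: 7 ABC-OH
Product: 8 (E)-1,2-dichlorovinyl ether of ABC-OH (ABC-O-CCl=CHCl)
Conditions: KH, THF, 0 °C; then Cl2C=CHCl, −50 °C to rt
Reagents that add atoms: trichloroethylene, ClC=C(Cl)Cl
Why: The phenoxide should add anti to dichloroacetylene formed in situ (dichlorovinyl ether route to ynol ethers), which gives the (E)-alkene and tolerates the hindered phenol because the electrophile is a linear alkyne.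

Step 7
Reactants: 8 (E)-1,2-dichlorovinyl ether of ABC-OH
Product: 10 methyl 3-(ABC-O)prop-2-ynoate, via lithium aryloxyacetylide 9 (not isolated)
Conditions: n-BuLi (2.2 equiv), THF, −78 to −40 °C; then ClCO2Me, −78 to 0 °C
Reagents that add atoms: methyl chloroformate, COC(=O)Cl
Why: β-Elimination and lithium–chlorine exchange should give the lithium alkynyl ether, which is acylated at carbon by the chloroformate (alkynide acylation); the two ortho methoxy groups block the sigmatropic pathway otherwise open to aryl ynol ethers.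

Step 8
Reactants: 11 2,6-dimethoxybenzene-1,4-diol
Product: 12 4-(benzyloxy)-2,6-dimethoxyphenol
Conditions: BnBr (1.0 equiv), K2CO3 (1.0 equiv), acetone, rt
Reagents that add atoms: benzyl bromide, BrCc1ccccc1
Why: In this Williamson etherification the unflanked C4 hydroxyl is both the more acidic and the less hindered one, so monoalkylation there should predominate.

Step 9
Reactants: 13 (3,4,5-trimethoxyphenyl)boronic acid; 1 4-bromo-2,6-dimethoxyphenol
Product: 14 5-bromo-1,3-dimethoxy-2-(3,4,5-trimethoxyphenoxy)benzene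
Conditions: Cu(OAc)2 (20 mol %), pyridine, 4 Å MS, CH2Cl2, O2 (1 atm), rt
Reagents that add atoms: none
Why: The Chan–Lam coupling of a boronic acid with a phenol runs at room temperature and leaves the aryl bromide untouched, so the bromophenol cannot oligomerise.

Step 10
Reactants: 14 5-bromo-1,3-dimethoxy-2-(3,4,5-trimethoxyphenoxy)benzene; 12 4-(benzyloxy)-2,6-dimethoxyphenol
Product: 15 5-(benzyloxy)-2-[3,5-dimethoxy-4-(3,4,5-trimethoxyphenoxy)phenoxy]-1,3-dimethoxybenzene
Conditions: CuI (10 mol %), picolinic acid (20 mol %), K3PO4, DMSO, 100 °C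
Reagents that add atoms: none
Why: Ullmann-type etherification of a hindered phenoxide with an aryl bromide that has two ortho hydrogens should add ring E.

Step 11
Reactants: 15 5-(benzyloxy)-2-[3,5-dimethoxy-4-(3,4,5-trimethoxyphenoxy)phenoxy]-1,3-dimethoxybenzene
Product: 16 4-[3,5-dimethoxy-4-(3,4,5-trimethoxyphenoxy)phenoxy]-3,5-dimethoxyphenol (EFG-OH)
Conditions: H2 (1 atm), 10% Pd/C, EtOAc–MeOH, rt
Reagents that add atoms: none
Why: Hydrogenolysis of the benzyl ether should free the unflanked phenol of ring E.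

Step 12
Reactants: 17 methyl 4-methoxy-3-oxobutanoate
Product: 18 methyl 2-chloro-4-methoxy-3-oxobutanoate
Conditions: SO2Cl2, CH2Cl2, 0 °C
Reagents that add atoms: sulfuryl chloride, O=S(=O)(Cl)Cl
Why: Electrophilic α-chlorination of a β-keto ester takes place at the doubly activated methylene.

Step 13
Reactants: 16 EFG-OH; 18 methyl 2-chloro-4-methoxy-3-oxobutanoate
Product: 19 methyl 2-(EFG-O)-4-methoxy-3-oxobutanoate
Conditions: K2CO3, acetone, rt
Reagents that add atoms: none
Why: SN2 displacement of the chloride of an α-chloro β-keto ester by an unhindered phenoxide (the classical route to 2-aryloxyacetoacetates) forms the future C2–O bond of ring D at an sp3 carbon.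

Step 14
Reactants: 19 methyl 2-(EFG-O)-4-methoxy-3-oxobutanoate; 10 methyl 3-(ABC-O)prop-2-ynoate
Product: 22 5-(ABC-O)-4-(EFG-O)-2-methoxybenzene-1,3-diol, via Michael adduct 20 (not isolated), via cyclohexenedione ester 21 (not isolated)
Conditions: Cs2CO3 (0.2 equiv), MeCN, 0 °C to rt; then t-BuOK (2.5 equiv), THF, 0 °C to rt; aq HCl
Reagents that add atoms: none
Why: Proposed new method: the caesium enolate of 19, formed only at the doubly activated C2, should add to the ester-polarised alkyne of 10 at its aryloxy-bearing carbon (carbo-Michael addition; protonation anti to the new bond places C2 cis to the ester, the (E)-alkene 20), which forms the C1–C2 bond and makes C2 quaternary. With C2 blocked, t-BuOK can enolise the ketone only towards C4, and this enolate closes ring D on the enoate ester by a Dieckmann condensation (6-(enolendo)-exo-trig, C4–C5 bond) to the diketonate of 21; the expelled methoxide then attacks the now superfluous ester on C2, and retro-Claisen loss of dimethyl carbonate leaves the aromatic resorcinolate of 22. The closest known reactions are the Michael–Claisen [3+3] annulation of ketones with acrylates to cyclohexane-1,3-diones and the base-mediated [3+3] benzannulation of 1,3-dicarbonyl compounds with ynones that ends in deacylative aromatisation; new here are the β-aryloxy alkynoate and the fully oxygenated ring. The selectivity needed is carbon against oxygen acylation in the closure: because C2 carries no hydrogen, the 2-pyranone that such keto enoates normally give cannot form, an enol lactone would be reopened by methoxide, and only carbon acylation leads to the stabilised diketonate and on to the arene. No stereocentre survives, since the quaternary centre of 20 and 21 is racemic and is erased on aromatisation.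

Step 15
Reactants: 22 5-(ABC-O)-4-(EFG-O)-2-methoxybenzene-1,3-diol
Product: 23 CNP0304148.0
Conditions: BBr3 (40 equiv), CH2Cl2, −78 °C to rt; then degassed H2O, 0 °C
Reagents that add atoms: none
Why: Lewis acid cleavage of aryl methyl ethers (BBr3 demethylation) should remove all fifteen methyl groups while the six diaryl ether bonds, inert to BBr3, stay in place.

Compound list
1 | 4-bromo-2,6-dimethoxyphenol | COc1cc(Br)cc(OC)c1O | starting material
2 | 2-(benzyloxy)-5-bromo-1,3-dimethoxybenzene | COc1cc(Br)cc(OC)c1OCc1ccccc1 | intermediate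
3 | 2,4,6-trimethoxyphenol | COc1cc(OC)c(O)c(OC)c1 | starting material
4 | 2-(benzyloxy)-1,3-dimethoxy-5-(2,4,6-trimethoxyphenoxy)benzene | COc1cc(OC)c(Oc2cc(OC)c(OCc3ccccc3)c(OC)c2)c(OC)c1 | intermediate
5 | 2,6-dimethoxy-4-(2,4,6-trimethoxyphenoxy)phenol | COc1cc(OC)c(Oc2cc(OC)c(O)c(OC)c2)c(OC)c1 | intermediate
6 | 2-(benzyloxy)-5-[2,6-dimethoxy-4-(2,4,6-trimethoxyphenoxy)phenoxy]-1,3-dimethoxybenzene | COc1cc(OC)c(Oc2cc(OC)c(Oc3cc(OC)c(OCc4ccccc4)c(OC)c3)c(OC)c2)c(OC)c1 | intermediate
7 | 4-[2,6-dimethoxy-4-(2,4,6-trimethoxyphenoxy)phenoxy]-2,6-dimethoxyphenol (ABC-OH) | COc1cc(OC)c(Oc2cc(OC)c(Oc3cc(OC)c(O)c(OC)c3)c(OC)c2)c(OC)c1 | intermediate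
8 | (E)-1,2-dichlorovinyl ether of ABC-OH | COc1cc(OC)c(Oc2cc(OC)c(Oc3cc(OC)c(O/C(Cl)=C\Cl)c(OC)c3)c(OC)c2)c(OC)c1 | intermediate
9 | lithium 2-(ABC-O)ethynide | COc1cc(OC)c(Oc2cc(OC)c(Oc3cc(OC)c(OC#C[Li])c(OC)c3)c(OC)c2)c(OC)c1 | intermediate
10 | methyl 3-(ABC-O)prop-2-ynoate | COc1cc(OC)c(Oc2cc(OC)c(Oc3cc(OC)c(OC#CC(=O)OC)c(OC)c3)c(OC)c2)c(OC)c1 | intermediate
11 | 2,6-dimethoxybenzene-1,4-diol | COc1cc(O)cc(OC)c1O | starting material
12 | 4-(benzyloxy)-2,6-dimethoxyphenol | COc1cc(OCc2ccccc2)cc(OC)c1O | intermediate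
13 | (3,4,5-trimethoxyphenyl)boronic acid | COc1cc(B(O)O)cc(OC)c1OC | starting material
14 | 5-bromo-1,3-dimethoxy-2-(3,4,5-trimethoxyphenoxy)benzene | COc1cc(Oc2c(OC)cc(Br)cc2OC)cc(OC)c1OC | intermediate
15 | 5-(benzyloxy)-2-[3,5-dimethoxy-4-(3,4,5-trimethoxyphenoxy)phenoxy]-1,3-dimethoxybenzene | COc1cc(Oc2c(OC)cc(Oc3c(OC)cc(OCc4ccccc4)cc3OC)cc2OC)cc(OC)c1OC | intermediate
16 | 4-[3,5-dimethoxy-4-(3,4,5-trimethoxyphenoxy)phenoxy]-3,5-dimethoxyphenol (EFG-OH) | COc1cc(Oc2c(OC)cc(Oc3c(OC)cc(O)cc3OC)cc2OC)cc(OC)c1OC | intermediate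
17 | methyl 4-methoxy-3-oxobutanoate | COCC(=O)CC(=O)OC | starting material
18 | methyl 2-chloro-4-methoxy-3-oxobutanoate (racemic) | COCC(=O)C(Cl)C(=O)OC | intermediate
19 | methyl 2-(EFG-O)-4-methoxy-3-oxobutanoate (racemic) | COCC(=O)C(C(=O)OC)Oc1cc(OC)c(Oc2cc(OC)c(Oc3cc(OC)c(OC)c(OC)c3)c(OC)c2)c(OC)c1 | intermediate
20 | dimethyl (E)-3-(ABC-O)-4-(EFG-O)-4-(2-methoxyacetyl)pent-2-enedioate (racemic) | COCC(=O)C(C(=O)OC)(Oc1cc(OC)c(Oc2cc(OC)c(Oc3cc(OC)c(OC)c(OC)c3)c(OC)c2)c(OC)c1)/C(Oc1c(OC)cc(Oc2c(OC)cc(Oc3c(OC)cc(OC)cc3OC)cc2OC)cc1OC)=C\C(=O)OC | intermediate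
21 | methyl 2-(ABC-O)-1-(EFG-O)-5-methoxy-4,6-dioxocyclohex-2-ene-1-carboxylate (diketo tautomer, racemic) | COC(=O)C1(Oc2cc(OC)c(Oc3cc(OC)c(Oc4cc(OC)c(OC)c(OC)c4)c(OC)c3)c(OC)c2)C(Oc2c(OC)cc(Oc3c(OC)cc(Oc4c(OC)cc(OC)cc4OC)cc3OC)cc2OC)=CC(=O)C(OC)C1=O | intermediate
22 | 5-(ABC-O)-4-(EFG-O)-2-methoxybenzene-1,3-diol | COc1c(O)cc(Oc2c(OC)cc(Oc3c(OC)cc(Oc4c(OC)cc(OC)cc4OC)cc3OC)cc2OC)c(Oc2cc(OC)c(Oc3cc(OC)c(Oc4cc(OC)c(OC)c(OC)c4)c(OC)c3)c(OC)c2)c1O | intermediate
23 | CNP0304148.0 | Oc1cc(O)c(Oc2cc(O)c(Oc3cc(O)c(Oc4cc(O)c(O)c(O)c4Oc4cc(O)c(Oc5cc(O)c(Oc6cc(O)c(O)c(O)c6)c(O)c5)c(O)c4)c(O)c3)c(O)c2)c(O)c1 | target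

Total step count: 15. Longest linear sequence: 9 steps (steps 1, 2, 3, 4, 5, 6, 7, 14, 15).

Steps most likely to fail

1. Step 14 (Proposed new method).
 - What may go wrong: conjugate addition of the hindered tertiary enolate may be slow or may go through oxygen; the adduct may form with the ester trans to C2, so that the ring cannot close; alkoxide may cleave the quaternary keto ester by a retro-Claisen reaction before cyclisation.
 - Fallback (known chemistry): it sets out from 7 and 16 and comes back to the route at 23. Commercial 5-iodo-1,2,3-trimethoxybenzene would be brominated ortho to iodine (NBS, MeCN) to 2-bromo-1-iodo-3,4,5-trimethoxybenzene F1. Ullmann etherification of 7 at the more reactive carbon–iodine bond (CuI, picolinic acid, K3PO4, DMSO, 80 °C) would give 2-bromo-1-(ABC-O)-3,4,5-trimethoxybenzene F2. Palladium-catalysed C–O coupling of F2 with 16 (Pd(OAc)2, t-BuXPhos, K3PO4, toluene, 100 °C) would give 1-(ABC-O)-2-(EFG-O)-3,4,5-trimethoxybenzene F3, the fully methylated heptamer. The conditions of step 15 would convert it into 23.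

2. Step 7.
 - What may go wrong: the electrophilic ynol ether ester may be hydrated or may oligomerise during isolation, and n-BuLi may lithiate a methoxyarene ring in competition.

3. Step 15.
 - What may go wrong: cleavage of fifteen methyl ethers may stop short, and the pyrogallol-type rings D and G may be oxidised by air during the long reaction and the chromatography of the free polyphenol.
 - Fallback: it sets out from 22 and comes back to the route at 23. The crude product of the BBr3 reaction would be peracetylated (Ac2O, pyridine, DMAP) to the heptadecaacetate of CNP0304148.0 F4, which is stable on silica and separable from under-demethylated material. Deacetylation under exclusion of air (NaOMe cat., degassed MeOH, then acidic resin) would release 23.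

Further compounds
F1 | step 14 | 2-bromo-1-iodo-3,4,5-trimethoxybenzene | COc1cc(I)c(Br)c(OC)c1OC
F2 | step 14 | 2-bromo-1-(ABC-O)-3,4,5-trimethoxybenzene | COc1cc(Oc2c(OC)cc(Oc3c(OC)cc(Oc4c(OC)cc(OC)cc4OC)cc3OC)cc2OC)c(Br)c(OC)c1OC
F3 | step 14 | 1-(ABC-O)-2-(EFG-O)-3,4,5-trimethoxybenzene | COc1cc(Oc2c(OC)cc(Oc3c(OC)cc(Oc4c(OC)cc(OC)cc4OC)cc3OC)cc2OC)c(Oc2cc(OC)c(Oc3cc(OC)c(Oc4cc(OC)c(OC)c(OC)c4)c(OC)c3)c(OC)c2)c(OC)c1OC
F4 | step 15 | heptadecaacetate of CNP0304148.0 | CC(=O)Oc1cc(OC(C)=O)c(Oc2cc(OC(C)=O)c(Oc3cc(OC(C)=O)c(Oc4cc(OC(C)=O)c(OC(C)=O)c(OC(C)=O)c4Oc4cc(OC(C)=O)c(Oc5cc(OC(C)=O)c(Oc6cc(OC(C)=O)c(OC(C)=O)c(OC(C)=O)c6)c(OC(C)=O)c5)c(OC(C)=O)c4)c(OC(C)=O)c3)c(OC(C)=O)c2)c(OC(C)=O)c1
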